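**Retrosynthetic overview**
1. Feature: the pyran ring (ring C), O1–C2(CH3)2–C3=C4, is fused at C4a/C8a beside the C5 methoxy group. It is a coumarin lactone whose C2 carbonyl oxygen has been exchanged for two methyl groups, and the cis C3=C4 bond is already present in the lactone.
2. Last disconnection: the 7-O-MOM group, then both aryl–C(=O) bonds of the dione. This leads back to a C6 aryllithium of the chromene, 1,4-dimethylpiperazine-2,3-dione as the two-carbon oxalyl unit, and 4-prenyloxyphenyllithium. No ketal and no strong acid are needed, which spares the prenyl ether and the chromene.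
3. Key disconnection: both C2–CH3 bonds and O1–C2, back to 7-hydroxy-5-methoxycoumarin and methyllithium.
4. First disconnection in the forward sense: C3=C4 and the lactone C–O bond, back to 2,4-dihydroxy-6-methoxybenzaldehyde and a stabilised ylide. The aldehyde carbon becomes C4, so the fusion next to C5–OMe is fixed.
5. Ring order: both benzene rings are bought. The lactone ring is closed in step 1, then opened and re-closed as the pyran in step 2. No further ring is formed.

Key step: step 2

Assumption: every compound marked as starting material in the compound list is taken to be a catalogue chemical.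

Step 1
Reactants: 1 2,4-dihydroxy-6-methoxybenzaldehyde; 2 ethyl (triphenylphosphoranylidene)acetate
Product: 5 7-hydroxy-5-methoxy-2H-chromen-2-one, via ethyl E-cinnamate 3 (not isolated), via ethyl Z-cinnamate 4 (not isolated)
Conditions: 2 (1.3 equiv), PhNEt2, reflux (about 215 °C), N2
Reagents that add atoms: ethyl (triphenylphosphoranylidene)acetate 2, CCOC(=O)C=P(c1ccccc1)(c1ccccc1)c1ccccc1
Why: A Wittig olefination with the stabilised ylide gives cinnamate 3, which at the reflux temperature of N,N-diethylaniline equilibrates with 4 and lactonises through the only ortho hydroxyl with loss of ethanol, a known one-pot coumarin synthesis from salicylaldehydes that tolerates free phenols and, since the other ortho position carries OMe and the aldehyde carbon becomes C4, places the methoxy group at C5 without ambiguity.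

Step 2
Reactants: 5 7-hydroxy-5-methoxy-2H-chromen-2-one; 6 methyllithium
Product: 9 5-methoxy-2,2-dimethyl-2H-chromen-7-ol, via Z-enone dilithium salt 7 (not isolated), via Z-triol 8 (not isolated)
Conditions: MeLi (4.5 equiv), THF, −78 → 0 °C; then AcOH, 0 °C → rt
Reagents that add atoms: methyllithium 6, [Li]C
Why: The first equivalent of MeLi is spent on the C7 hydroxyl; the next adds to the lactone carbonyl C2, the cyclic hemiketal alkoxide opens at O1–C2 to the Z-enone 7, and a further MeLi adds to its ketone, so that both C2–CH3 bonds are made in one flask and the trilithium salt of 8 results. Acetic acid frees triol 8, whose tertiary allylic hydroxyl ionises easily because the cation is delocalised to C4 and from there onto the oxygens at C5, C7 and C8a. The only ring closed is the pyran: the C8a oxygen attacks the tertiary terminus C2 in a six-membered O1–C2 closure, which may equally be read as the oxa-6π electrocyclisation of the vinylogous ortho-quinone methide, and no other oxygen can compete because the second ortho position carries OMe and the C7 hydroxyl is para to the chain. The closest known reaction type is the conversion of coumarins into 2,2-dialkyl-2H-chromenes with excess methyl Grignard reagent or methyllithium followed by acid cyclodehydration. No stereocentre is created, and the cis geometry of C3=C4 is carried over from the lactone ring. The step needs 1,2- rather than 1,4-addition, which the hard, uncomplexed organolithium at low temperature favours and which the C7 phenoxide supports by feeding charge through C4a into the C4=C3–C2=O system.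

Step 3
Reactants: 9 5-methoxy-2,2-dimethyl-2H-chromen-7-ol
Product: 10 5-methoxy-7-(methoxymethoxy)-2,2-dimethyl-2H-chromene
Conditions: NaH (1.2 equiv), MOMCl (1.2 equiv), DMF, 0 °C → rt
Reagents that add atoms: chloromethyl methyl ether (MOMCl), COCCl
Why: Williamson-type O-alkylation of the single phenol with the highly reactive chloromethyl ether is fast at 0 °C under basic conditions that leave the acid-sensitive chromene untouched, and the MOM acetal both masks the acidic proton and serves as the coordinating group for the metalation in step 5.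

Step 4
Reactants: 11 4-bromophenol; 12 1-bromo-3-methylbut-2-ene (prenyl bromide)
Product: 13 1-bromo-4-[(3-methylbut-2-en-1-yl)oxy]benzene
Conditions: K2CO3 (1.5 equiv), 12 (1.1 equiv), acetone, reflux
Reagents that add atoms: prenyl bromide 12, CC(C)=CCBr
Why: Williamson ether synthesis, in which the phenoxide displaces the primary allylic bromide by SN2 at oxygen under mild carbonate conditions, with the aryl bromide inert.

Step 5
Reactants: 10 5-methoxy-7-(methoxymethoxy)-2,2-dimethyl-2H-chromene; 14 1,4-dimethylpiperazine-2,3-dione; 13 1-bromo-4-[(3-methylbut-2-en-1-yl)oxy]benzene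
Product: 19 1-[5-methoxy-7-(methoxymethoxy)-2,2-dimethyl-2H-chromen-6-yl]-2-{4-[(3-methylbut-2-en-1-yl)oxy]phenyl}ethane-1,2-dione, via C6 aryllithium 15 (not isolated), via mono-adduct 16 (not isolated), via 4-prenyloxyphenyllithium 17 (not isolated), via bis-adduct 18 (not isolated)
Conditions: (a) 10, n-BuLi (1.1 equiv), THF, 0 °C, 1 h; (b) 14 (1.1 equiv), THF, −78 → 0 °C; (c) 17 [from 13 (1.6 equiv), n-BuLi (1.5 equiv), THF, −78 °C], −78 → 0 °C; (d) 1 M HCl, 0 °C, short contact
Reagents that add atoms: 1,4-dimethylpiperazine-2,3-dione 14, CN1CCN(C)C(=O)C1=O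
Why: Directed ortho-metalation should place lithium at C6, the position held between the two freely coordinating OMe and OMOM oxygens (C8 is also flanked by two oxygens, but O1 is a tert-alkyl aryl ether screened by the C2 methyl groups), and the known sequential addition of two different organolithiums to 1,4-dimethylpiperazine-2,3-dione then builds the unsymmetrical dione, because each tetrahedral lithium aminal alkoxide persists until the acid quench so that no ketone ever meets an organolithium, the hindered 15 being offered the free diamide first and the small 17 in excess second, while the stereocentres of 16 and 18 are transient and vanish on hydrolysis.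

Step 6
Reactants: 19 1-[5-methoxy-7-(methoxymethoxy)-2,2-dimethyl-2H-chromen-6-yl]-2-{4-[(3-methylbut-2-en-1-yl)oxy]phenyl}ethane-1,2-dione
Product: 21 ficucaricone C, via aryl TMS ether 20 (not isolated)
Conditions: TMSOTf (2 equiv), 2,2'-bipyridyl (3 equiv), MeCN, 0 °C → rt; then H2O, rt
Reagents that add atoms: none
Why: The TMSOTf–2,2'-bipyridyl pair is a known, essentially non-acidic method for aryl MOM ethers in which the silyl-activated acetal is cleaved to aryl silyl ether 20 and water then frees the phenol, here held by a hydrogen bond to the C6 carbonyl, and since neither a free Brønsted acid nor an alcohol solvent (which could trap the hydroxy-dione as a cyclic mixed ketal) is present, the prenyl aryl ether, the C3=C4 bond and the dione should persist.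

**Compound list**
1 | 2,4-dihydroxy-6-methoxybenzaldehyde | COc1cc(O)cc(O)c1C=O | starting material
2 | ethyl (triphenylphosphoranylidene)acetate | CCOC(=O)C=P(c1ccccc1)(c1ccccc1)c1ccccc1 | starting material
3 | ethyl (2E)-3-(2,4-dihydroxy-6-methoxyphenyl)prop-2-enoate | CCOC(=O)/C=C/c1c(O)cc(O)cc1OC | intermediate
4 | ethyl (2Z)-3-(2,4-dihydroxy-6-methoxyphenyl)prop-2-enoate | CCOC(=O)/C=C\c1c(O)cc(O)cc1OC | intermediate
5 | 7-hydroxy-5-methoxy-2H-chromen-2-one | COc1cc(O)cc2oc(=O)ccc12 | intermediate
6 | methyllithium | [Li]C | starting material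
7 | dilithium salt of (3Z)-4-(2,4-dihydroxy-6-methoxyphenyl)but-3-en-2-one | CC(=O)/C=C\c1c(O[Li])cc(O[Li])cc1OC | intermediate
8 | 4-[(1Z)-3-hydroxy-3-methylbut-1-en-1-yl]-5-methoxybenzene-1,3-diol | CC(C)(O)/C=C\c1c(O)cc(O)cc1OC | intermediate
9 | 5-methoxy-2,2-dimethyl-2H-chromen-7-ol | COc1cc(O)cc2OC(C)(C)C=Cc12 | intermediate
10 | 5-methoxy-7-(methoxymethoxy)-2,2-dimethyl-2H-chromene | COCOc1cc(OC)c2C=CC(C)(C)Oc2c1 | intermediate
11 | 4-bromophenol | Oc1ccc(Br)cc1 | starting material
12 | 1-bromo-3-methylbut-2-ene (prenyl bromide) | CC(C)=CCBr | starting material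
13 | 1-bromo-4-[(3-methylbut-2-en-1-yl)oxy]benzene | CC(C)=CCOc1ccc(Br)cc1 | intermediate
14 | 1,4-dimethylpiperazine-2,3-dione | CN1CCN(C)C(=O)C1=O | starting material
15 | [5-methoxy-7-(methoxymethoxy)-2,2-dimethyl-2H-chromen-6-yl]lithium | COCOc1cc2OC(C)(C)C=Cc2c(OC)c1[Li] | intermediate
16 | lithium 2-[5-methoxy-7-(methoxymethoxy)-2,2-dimethyl-2H-chromen-6-yl]-1,4-dimethyl-3-oxopiperazin-2-olate (racemic) | COCOc1cc2OC(C)(C)C=Cc2c(OC)c1C1(O[Li])N(C)CCN(C)C1=O | intermediate
17 | {4-[(3-methylbut-2-en-1-yl)oxy]phenyl}lithium | CC(C)=CCOc1ccc([Li])cc1 | intermediate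
18 | dilithium 2-[5-methoxy-7-(methoxymethoxy)-2,2-dimethyl-2H-chromen-6-yl]-1,4-dimethyl-3-{4-[(3-methylbut-2-en-1-yl)oxy]phenyl}piperazine-2,3-diolate (mixture of diastereomers, of no consequence) | COCOc1cc2OC(C)(C)C=Cc2c(OC)c1C1(O[Li])N(C)CCN(C)C1(O[Li])c1ccc(OCC=C(C)C)cc1 | intermediate
19 | 1-[5-methoxy-7-(methoxymethoxy)-2,2-dimethyl-2H-chromen-6-yl]-2-{4-[(3-methylbut-2-en-1-yl)oxy]phenyl}ethane-1,2-dione | COCOc1cc2OC(C)(C)C=Cc2c(OC)c1C(=O)C(=O)c1ccc(OCC=C(C)C)cc1 | intermediate
20 | 1-{5-methoxy-2,2-dimethyl-7-[(trimethylsilyl)oxy]-2H-chromen-6-yl}-2-{4-[(3-methylbut-2-en-1-yl)oxy]phenyl}ethane-1,2-dione | COc1c2C=CC(C)(C)Oc2cc(O[Si](C)(C)C)c1C(=O)C(=O)c1ccc(OCC=C(C)C)cc1 | intermediate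
21 | ficucaricone C, 1-(7-hydroxy-5-methoxy-2,2-dimethyl-2H-chromen-6-yl)-2-{4-[(3-methylbut-2-en-1-yl)oxy]phenyl}ethane-1,2-dione (no stereocentre) | COc1c2c(cc(O)c1C(=O)C(=O)c1ccc(OCC=C(C)C)cc1)OC(C)(C)C=C2 | target

**Step count:** 6 steps in total. The longest linear sequence is 5 steps (steps 1, 2, 3, 5, 6). Step 4 is a one-step side branch.

**Steps most likely to fail**

**Step 5.**
- What may go wrong: the deprotonation may be shared between C6 and C8, because C8 also lies between two oxygens. A C8 lithio species would carry the dione to the wrong carbon.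
- A second weak point is statistical distribution of the two aryllithiums over the diamide. The order of addition is meant to hold this down.
- The fallback replaces C–H metalation by halogen–lithium exchange on a bromide whose position is fixed by blocking. It sets out from coumarin 5 and comes back at aryllithium 15.
- Iodination of 5 (I2, KI, aqueous NH3) goes to C8 in 7-hydroxycoumarins and should give 7-hydroxy-8-iodo-5-methoxy-2H-chromen-2-one F1.
- NBS in MeCN at 0 °C then finds only one free activated ring position and should give 6-bromo-7-hydroxy-8-iodo-5-methoxy-2H-chromen-2-one F2.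
- Transfer hydrogenolysis of the weaker carbon–iodine bond (Pd(OAc)2 cat., HCO2Na, DMF) should leave 6-bromo-7-hydroxy-5-methoxy-2H-chromen-2-one F3.
- The addition and cyclodehydration of step 2 are then run with the methylcerium reagent from MeLi and CeCl3, so that bromine–metal exchange is suppressed. This should give 6-bromo-5-methoxy-2,2-dimethyl-2H-chromen-7-ol F4.
- NaH/MOMCl should give 6-bromo-5-methoxy-7-(methoxymethoxy)-2,2-dimethyl-2H-chromene F5.
- n-BuLi in THF at −78 °C converts F5 into 15 with the metal fixed at C6, and step 5 continues from operation (b).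

**Step 2.**
- What may go wrong: conjugate addition at C4, enolisation of the methyl ketone in 7 in place of the second addition, sluggish reaction of a poorly soluble phenoxide, or acid-induced oligomerisation of the electron-rich chromenol during closure.
- The fallback removes the Michael position before the organometallic step and restores the alkene at the end. It sets out from 5 and comes back at 10.
- Hydrogenation (H2, Pd/C, EtOAc) should give 7-hydroxy-5-methoxy-3,4-dihydro-2H-chromen-2-one F6, a reactive aryl ester that is no longer conjugated with the phenoxide.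
- Excess MeMgBr in THF should give 4-(3-hydroxy-3-methylbutyl)-5-methoxybenzene-1,3-diol F7.
- Catalytic p-TsOH in warm toluene closes the tertiary cation onto the ortho phenol to give 5-methoxy-2,2-dimethyl-3,4-dihydro-2H-chromen-7-ol F8.
- NaH/MOMCl gives 5-methoxy-7-(methoxymethoxy)-2,2-dimethyl-3,4-dihydro-2H-chromene F9.
- DDQ in refluxing dioxane dehydrogenates C3–C4 to 10, by hydride abstraction from the benzylic C4, which the ortho and para oxygens activate.

**Step 6.**
- What may go wrong: activation by the silyl triflate may also ionise the allylic aryl ether, with loss of the prenyl group. Alternatively, the MOM ether beside the C6 acyl group may react so slowly that harsher acid is needed, which endangers the prenyl ether further.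
- The fallback moves the prenylation to the very end, so that no prenyl ether ever meets an acid. It sets out from 11 and 10 and comes back at 21.
- Phenol 11 is protected (NaH, MOMCl, DMF) as 1-bromo-4-(methoxymethoxy)benzene F10.
- F10 is exchanged with n-BuLi at −78 °C to [4-(methoxymethoxy)phenyl]lithium F11, which is used in place of 17 in the protocol of step 5.
- Mono-adduct 16 then passes into dilithium 2-[5-methoxy-7-(methoxymethoxy)-2,2-dimethyl-2H-chromen-6-yl]-3-[4-(methoxymethoxy)phenyl]-1,4-dimethylpiperazine-2,3-diolate F12.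
- After the quench this gives 1-[5-methoxy-7-(methoxymethoxy)-2,2-dimethyl-2H-chromen-6-yl]-2-[4-(methoxymethoxy)phenyl]ethane-1,2-dione F13.
- 2 M HCl in THF at 45 °C removes both MOM groups to give 1-(7-hydroxy-5-methoxy-2,2-dimethyl-2H-chromen-6-yl)-2-(4-hydroxyphenyl)ethane-1,2-dione F14.
- K2CO3 (1.1 equiv) and 12 (1.05 equiv) in DMF at rt should alkylate only the free 4'-hydroxyl, since the 7-hydroxyl is tied up in the hydrogen bond to the C6 carbonyl. This gives 21.

**Further compounds**
F1 | step 5 | 7-hydroxy-8-iodo-5-methoxy-2H-chromen-2-one | Ic1c(O)cc(OC)c2ccc(=O)oc12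
F2 | step 5 | 6-bromo-7-hydroxy-8-iodo-5-methoxy-2H-chromen-2-one | Ic1c(O)c(Br)c(OC)c2ccc(=O)oc12
F3 | step 5 | 6-bromo-7-hydroxy-5-methoxy-2H-chromen-2-one | COc1c(Br)c(O)cc2oc(=O)ccc12
F4 | step 5 | 6-bromo-5-methoxy-2,2-dimethyl-2H-chromen-7-ol | COc1c(Br)c(O)cc2OC(C)(C)C=Cc12
F5 | step 5 | 6-bromo-5-methoxy-7-(methoxymethoxy)-2,2-dimethyl-2H-chromene | COCOc1cc2OC(C)(C)C=Cc2c(OC)c1Br
F6 | step 2 | 7-hydroxy-5-methoxy-3,4-dihydro-2H-chromen-2-one | COc1cc(O)cc2OC(=O)CCc12
F7 | step 2 | 4-(3-hydroxy-3-methylbutyl)-5-methoxybenzene-1,3-diol | CC(C)(O)CCc1c(O)cc(O)cc1OC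
F8 | step 2 | 5-methoxy-2,2-dimethyl-3,4-dihydro-2H-chromen-7-ol | COc1cc(O)cc2OC(C)(C)CCc12
F9 | step 2 | 5-methoxy-7-(methoxymethoxy)-2,2-dimethyl-3,4-dihydro-2H-chromene | COCOc1cc(OC)c2CCC(C)(C)Oc2c1
F10 | step 6 | 1-bromo-4-(methoxymethoxy)benzene | COCOc1ccc(Br)cc1
F11 | step 6 | [4-(methoxymethoxy)phenyl]lithium | COCOc1ccc([Li])cc1
F12 | step 6 | dilithium 2-[5-methoxy-7-(methoxymethoxy)-2,2-dimethyl-2H-chromen-6-yl]-3-[4-(methoxymethoxy)phenyl]-1,4-dimethylpiperazine-2,3-diolate | COCOc1cc2OC(C)(C)C=Cc2c(OC)c1C1(O[Li])N(C)CCN(C)C1(O[Li])c1ccc(OCOC)cc1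
F13 | step 6 | 1-[5-methoxy-7-(methoxymethoxy)-2,2-dimethyl-2H-chromen-6-yl]-2-[4-(methoxymethoxy)phenyl]ethane-1,2-dione | COCOc1cc2OC(C)(C)C=Cc2c(OC)c1C(=O)C(=O)c1ccc(OCOC)cc1
F14 | step 6 | 1-(7-hydroxy-5-methoxy-2,2-dimethyl-2H-chromen-6-yl)-2-(4-hydroxyphenyl)ethane-1,2-dione | COc1c2C=CC(C)(C)Oc2cc(O)c1C(=O)C(=O)c1ccc(O)cc1
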